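The quinone half is numbered as a 2-ethyl-3-oxy-1,4-naphthoquinone. Its ring atoms C1(=O)–C2(Et)=C3(O)–C4(=O) map onto the four carbons of a squaric acid derivative, and fusion carbon C8a, next to the C8 oxygen, is the free ortho position of a 2,3,5-trioxygenated aryl group. A 4-aryl-4-hydroxycyclobutenone, a ring absent from the target, is therefore heated: electrocyclic opening to a dienylketene and 6π closure form the C1–C8a bond and, after hydrolysis, give the protected 2-ethyl-3-hydroxynaphthoquinone. Both halves of the target are this monomer. A reagent-controlled oxidative dehydrodimerisation (chiral trivalent iodine) joins O3 of one unit to C2 of the other, creating the trione and the S ether centre; acidolysis of six PMB ethers completes the route.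

Key step: step 6

Assumption: the sense of induction of the chiral iodine reagent in step 8 cannot be fixed on paper; the enantiomer that favours the (S)-dimer is meant.
Remark: PMB = 4-methoxybenzyl. The target is treated as the tautomer drawn (carbonyls on the quinone and trione rings, benzenoid trihydroxy rings). The iodane of step 8 is an isolable reagent made beforehand from the corresponding iodoarene and is not counted as a step.

Step 1
Reactants: 1 3-bromo-4,5-dihydroxybenzaldehyde
Product: 2 3-bromo-4,5-bis[(4-methoxybenzyl)oxy]benzaldehyde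
Conditions: PMBCl, K2CO3, Bu4NI (cat.), DMF, 60 °C
Reagents that add atoms: 4-methoxybenzyl chloride, COc1ccc(CCl)cc1
Why: Williamson etherification of both phenols by the benzylic chloride under carbonate base should proceed cleanly, and no stereocentre is involved.

Step 2
Reactants: 2 3-bromo-4,5-bis[(4-methoxybenzyl)oxy]benzaldehyde
Product: 4 3-bromo-4,5-bis[(4-methoxybenzyl)oxy]phenol, via aryl formate 3 (not isolated)
Conditions: mCPBA, CH2Cl2, 0 °C to rt; then K2CO3 (cat.), MeOH, rt
Reagents that add atoms: mCPBA, OOC(=O)c1cccc(Cl)c1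
Why: Baeyer–Villiger oxidation of the aldehyde, in which the electron-rich aryl group (para oxygen) migrates to oxygen, should give the formate, which methanolysis converts into the phenol.

Step 3
Reactants: 4 3-bromo-4,5-bis[(4-methoxybenzyl)oxy]phenol
Product: 5 1-bromo-2,3,5-tris[(4-methoxybenzyl)oxy]benzene
Conditions: PMBCl, K2CO3, Bu4NI (cat.), DMF, 60 °C
Reagents that add atoms: 4-methoxybenzyl chloride, COc1ccc(CCl)cc1
Why: Williamson etherification of the remaining phenol completes the aryl bromide whose bromine marks the future C4a and whose free ortho carbon is the future C8a.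

Step 4
Reactants: 6 dimethyl squarate
Product: 8 3-ethyl-4-methoxycyclobut-3-ene-1,2-dione, via lithium alkoxide adduct 7 (not isolated)
Conditions: EtLi, THF, –78 °C; then (CF3CO)2O, –78 °C; then H2O, 0 °C
Reagents that add atoms: ethyllithium, [Li]CC; water, O
Why: 1,2-addition of the organolithium to one squarate carbonyl, followed by trifluoroacetylation and ionisation of the carbinol with 1,3-transposition (water adds to the methoxy-stabilised cation and methanol is lost), is the standard conversion of a dialkyl squarate into a 3-alkyl-4-alkoxycyclobutenedione.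

Step 5
Reactants: 5 1-bromo-2,3,5-tris[(4-methoxybenzyl)oxy]benzene; 8 3-ethyl-4-methoxycyclobut-3-ene-1,2-dione
Product: 10 rac-2-ethyl-4-hydroxy-3-methoxy-4-{2,3,5-tris[(4-methoxybenzyl)oxy]phenyl}cyclobut-2-en-1-one, via aryllithium 9 (not isolated)
Conditions: n-BuLi, THF, –78 °C; then 8, THF, –78 °C; then aq NH4Cl
Reagents that add atoms: none
Why: Bromine–lithium exchange gives aryllithium 9, which should add 1,2 to the ketone-like carbonyl of 8 next to the methoxy-bearing carbon (the other carbonyl is deactivated as a vinylogous ester), so that the ethyl group sits next to the remaining cyclobutenone carbonyl; the new carbinol centre is racemic and is destroyed in step 6.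

Step 6
Reactants: 10 rac-2-ethyl-4-hydroxy-3-methoxy-4-{2,3,5-tris[(4-methoxybenzyl)oxy]phenyl}cyclobut-2-en-1-one
Product: 13 2-ethyl-3-methoxy-5,6,8-tris[(4-methoxybenzyl)oxy]naphthalene-1,4-dione, via dienylketene 11 (not isolated), via hydroquinone 12 (not isolated)
Conditions: p-xylene, 138 °C, argon; then Ag2O, rt
Reagents that add atoms: none
Why: Heating opens the cyclobutenone by conrotatory 4π electrocyclic cleavage of its C1–C4 bond, the donor hydroxyl rotating outward so that the aryl group of dienylketene 11 lies cis to the ketene carbon. That carbon then bonds to the only unsubstituted ortho carbon of the aryl ring in a thermal 6π electrocyclisation, which creates the bond between the future quinone carbonyl next to the ethyl-bearing carbon and fusion carbon C8a; tautomerisation gives hydroquinone 12, which Ag2O oxidises to quinone 13. The closest known reaction type is the Moore rearrangement of 4-aryl-4-hydroxycyclobutenones to naphthoquinones. The one ring closed, the six-membered quinone ring, is closed by disrotatory 6π electrocyclisation, while the four-membered ring, which is not in the target, is consumed. No stereocentre is formed and the racemic carbinol centre of 10 disappears. The step needs regioselectivity and torquoselectivity: the second ortho carbon bears a PMB ether and cannot aromatise after closure, the ethyl-next-to-ketene arrangement was fixed by the addition in step 5, and the outward preference of the hydroxyl keeps it away from the ketene.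

Step 7
Reactants: 13 2-ethyl-3-methoxy-5,6,8-tris[(4-methoxybenzyl)oxy]naphthalene-1,4-dione
Product: 14 2-ethyl-3-hydroxy-5,6,8-tris[(4-methoxybenzyl)oxy]naphthalene-1,4-dione
Conditions: LiOH, THF/H2O, 0 °C to rt; then 1 M HCl to pH 3, 0 °C
Reagents that add atoms: lithium hydroxide, [Li+].[OH-]
Why: The 3-methoxyquinone is a vinylogous ester and should undergo conjugate addition–elimination with hydroxide, whereas the aryl PMB ethers are inert to base.

Step 8
Reactants: 14 2-ethyl-3-hydroxy-5,6,8-tris[(4-methoxybenzyl)oxy]naphthalene-1,4-dione (two molecules)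
Product: 15 (2S)-2-ethyl-2-({3-ethyl-5,7,8-tris[(4-methoxybenzyl)oxy]-1,4-dioxo-1,4-dihydronaphthalen-2-yl}oxy)-5,6,8-tris[(4-methoxybenzyl)oxy]naphthalene-1,3,4(2H)-trione
Conditions: C2-symmetric 2,6-bis[1-(methoxycarbonyl)ethoxy]phenyliodine diacetate, ArI(OAc)2 (0.5 equiv, the enantiomer that gives 15), CH2Cl2, –40 °C to 0 °C
Reagents that add atoms: none
Why: Proposed new method: the acidic 3-hydroxyl groups of two molecules of 14 should displace both acetates on trivalent iodine, and reductive loss of the iodoarene should then transfer one quinonyloxy ligand to C2 of the iodine-bound enolate of the other (ligand coupling of the SN2' type), forming the tertiary C2–O bond and the 1,3,4-trione while the C2-symmetric lactate arms shield one face of C2 so that the S centre is set by the reagent; the closest known reaction types are the dehydrodimerisation of 2-hydroxy-3-alkyl-1,4-naphthoquinones by PbO2 to racemic quinonyl ethers of this kind and the enantioselective oxidative dearomatisation of naphthols with oxygen nucleophiles by chiral aryl iodine reagents.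

Step 9
Reactants: 15 (2S)-2-ethyl-2-({3-ethyl-5,7,8-tris[(4-methoxybenzyl)oxy]-1,4-dioxo-1,4-dihydronaphthalen-2-yl}oxy)-5,6,8-tris[(4-methoxybenzyl)oxy]naphthalene-1,3,4(2H)-trione
Product: 16 (2S)-2-ethyl-2-[(3-ethyl-5,7,8-trihydroxy-1,4-dioxo-1,4-dihydronaphthalen-2-yl)oxy]-5,6,8-trihydroxynaphthalene-1,3,4(2H)-trione
Conditions: CF3CO2H, pentamethylbenzene, CH2Cl2, 0 °C
Reagents that add atoms: none
Why: Acidolysis of the six aryl PMB ethers with Friedel–Crafts capture of the 4-methoxybenzyl cation by pentamethylbenzene should free the phenols, while the quaternary centre has no enolisable hydrogen and its ether cannot ionise between two carbonyls, so linkage and configuration should persist.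

Compound list
1 | 3-bromo-4,5-dihydroxybenzaldehyde | O=Cc1cc(O)c(O)c(Br)c1 | starting material
2 | 3-bromo-4,5-bis[(4-methoxybenzyl)oxy]benzaldehyde | O=Cc1cc(OCc2ccc(OC)cc2)c(OCc2ccc(OC)cc2)c(Br)c1 | intermediate
3 | 3-bromo-4,5-bis[(4-methoxybenzyl)oxy]phenyl formate (not isolated) | O=COc1cc(OCc2ccc(OC)cc2)c(OCc2ccc(OC)cc2)c(Br)c1 | intermediate
4 | 3-bromo-4,5-bis[(4-methoxybenzyl)oxy]phenol | Oc1cc(OCc2ccc(OC)cc2)c(OCc2ccc(OC)cc2)c(Br)c1 | intermediate
5 | 1-bromo-2,3,5-tris[(4-methoxybenzyl)oxy]benzene | Brc1cc(OCc2ccc(OC)cc2)cc(OCc2ccc(OC)cc2)c1OCc1ccc(OC)cc1 | intermediate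
6 | dimethyl squarate (3,4-dimethoxycyclobut-3-ene-1,2-dione) | COC1=C(OC)C(=O)C1=O | starting material
7 | lithium 1-ethyl-2,3-dimethoxy-4-oxocyclobut-2-en-1-olate, racemic (not isolated) | CCC1([O-])C(OC)=C(OC)C1=O.[Li+] | intermediate
8 | 3-ethyl-4-methoxycyclobut-3-ene-1,2-dione | CCC1=C(OC)C(=O)C1=O | intermediate
9 | {2,3,5-tris[(4-methoxybenzyl)oxy]phenyl}lithium (not isolated) | [Li]c1cc(OCc2ccc(OC)cc2)cc(OCc2ccc(OC)cc2)c1OCc1ccc(OC)cc1 | intermediate
10 | rac-2-ethyl-4-hydroxy-3-methoxy-4-{2,3,5-tris[(4-methoxybenzyl)oxy]phenyl}cyclobut-2-en-1-one | CCC1=C(OC)C(O)(c2cc(OCc3ccc(OC)cc3)cc(OCc3ccc(OC)cc3)c2OCc2ccc(OC)cc2)C1=O | intermediate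
11 | (3Z)-2-ethyl-4-hydroxy-3-methoxy-4-{2,3,5-tris[(4-methoxybenzyl)oxy]phenyl}buta-1,3-dien-1-one (not isolated) | CCC(=C=O)/C(OC)=C(/O)c1cc(OCc2ccc(OC)cc2)cc(OCc2ccc(OC)cc2)c1OCc1ccc(OC)cc1 | intermediate
12 | 2-ethyl-3-methoxy-5,6,8-tris[(4-methoxybenzyl)oxy]naphthalene-1,4-diol (not isolated) | CCc1c(OC)c(O)c2c(OCc3ccc(OC)cc3)c(OCc3ccc(OC)cc3)cc(OCc3ccc(OC)cc3)c2c1O | intermediate
13 | 2-ethyl-3-methoxy-5,6,8-tris[(4-methoxybenzyl)oxy]naphthalene-1,4-dione | CCC1=C(OC)C(=O)c2c(OCc3ccc(OC)cc3)c(OCc3ccc(OC)cc3)cc(OCc3ccc(OC)cc3)c2C1=O | intermediate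
14 | 2-ethyl-3-hydroxy-5,6,8-tris[(4-methoxybenzyl)oxy]naphthalene-1,4-dione | CCC1=C(O)C(=O)c2c(OCc3ccc(OC)cc3)c(OCc3ccc(OC)cc3)cc(OCc3ccc(OC)cc3)c2C1=O | intermediate
15 | (2S)-2-ethyl-2-({3-ethyl-5,7,8-tris[(4-methoxybenzyl)oxy]-1,4-dioxo-1,4-dihydronaphthalen-2-yl}oxy)-5,6,8-tris[(4-methoxybenzyl)oxy]naphthalene-1,3,4(2H)-trione | CCC1=C(O[C@]2(CC)C(=O)C(=O)c3c(OCc4ccc(OC)cc4)c(OCc4ccc(OC)cc4)cc(OCc4ccc(OC)cc4)c3C2=O)C(=O)c2c(OCc3ccc(OC)cc3)c(OCc3ccc(OC)cc3)cc(OCc3ccc(OC)cc3)c2C1=O | intermediate
16 | (2S)-2-ethyl-2-[(3-ethyl-5,7,8-trihydroxy-1,4-dioxo-1,4-dihydronaphthalen-2-yl)oxy]-5,6,8-trihydroxynaphthalene-1,3,4(2H)-trione | CCC1=C(O[C@]2(CC)C(=O)C(=O)c3c(O)c(O)cc(O)c3C2=O)C(=O)c2c(O)c(O)cc(O)c2C1=O | target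

Total step count: 9 steps.
Longest linear sequence: 8 steps (steps 1, 2, 3, 5, 6, 7, 8, 9 from compound 1); step 4 is a one-step side branch from compound 6.

Steps most likely to fail

1. Step 8 (proposed new method). The iodine-bound enolate may be captured by acetate instead of by the oxygen of a second quinone, and the reagent may not discriminate the two faces of C2 well enough. Fallback: the route sets out again from 14, which would be oxidised with PbO2 in AcOH at rt, the known dehydrodimerisation of 2-hydroxy-3-alkyl-1,4-naphthoquinones, to give the racemic hexakis(4-methoxybenzyl) dimer F1. Preparative HPLC on a chiral stationary phase (amylose tris(3,5-dimethylphenylcarbamate)) would then separate 15 from its antipode, the (R)-configured hexakis(4-methoxybenzyl) dimer F2, and the route is rejoined at 15.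

2. Step 6 (key step). The dienylketene may lactonise through its own hydroxyl after inward rotation, or decompose thermally before it closes onto the arene. Fallback: the route sets out from 10, which would be silylated with 1-(trimethylsilyl)imidazole in CH2Cl2 to the trimethylsilyl ether F3, so that no free hydroxyl can reach the ketene. Thermolysis in p-xylene would then give, by the same ring opening and 6π closure, the 4-(trimethylsilyloxy)naphthalen-1-ol F4. KF in MeOH would cleave the silyl ether to hydroquinone 12, and Ag2O would oxidise it, so that the route is rejoined at 13.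

3. Step 9. Acid may cleave the quinonyl ether linkage, and 4-methoxybenzyl cations that escape the scavenger may alkylate the freed polyphenol at carbon. Fallback: the route sets out from 15 and removes the PMB groups oxidatively instead of by acidolysis, with DDQ in CH2Cl2/pH 7 buffer at rt (hydride abstraction from the benzylic position and hydrolysis of the resulting oxocarbenium ion). No carbocation is released and no new intermediate is made; the route comes back at 16.

Further compounds
F1 | step 8 | racemic hexakis(4-methoxybenzyl) dimer (racemate of 15) | CCC1=C(OC2(CC)C(=O)C(=O)c3c(OCc4ccc(OC)cc4)c(OCc4ccc(OC)cc4)cc(OCc4ccc(OC)cc4)c3C2=O)C(=O)c2c(OCc3ccc(OC)cc3)c(OCc3ccc(OC)cc3)cc(OCc3ccc(OC)cc3)c2C1=O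
F2 | step 8 | (R)-configured hexakis(4-methoxybenzyl) dimer (antipode of 15) | CCC1=C(O[C@@]2(CC)C(=O)C(=O)c3c(OCc4ccc(OC)cc4)c(OCc4ccc(OC)cc4)cc(OCc4ccc(OC)cc4)c3C2=O)C(=O)c2c(OCc3ccc(OC)cc3)c(OCc3ccc(OC)cc3)cc(OCc3ccc(OC)cc3)c2C1=O
F3 | step 6 | rac-2-ethyl-3-methoxy-4-{2,3,5-tris[(4-methoxybenzyl)oxy]phenyl}-4-[(trimethylsilyl)oxy]cyclobut-2-en-1-one (trimethylsilyl ether of 10) | CCC1=C(OC)C(O[Si](C)(C)C)(c2cc(OCc3ccc(OC)cc3)cc(OCc3ccc(OC)cc3)c2OCc2ccc(OC)cc2)C1=O
F4 | step 6 | 2-ethyl-3-methoxy-5,6,8-tris[(4-methoxybenzyl)oxy]-4-[(trimethylsilyl)oxy]naphthalen-1-ol | CCc1c(OC)c(O[Si](C)(C)C)c2c(OCc3ccc(OC)cc3)c(OCc3ccc(OC)cc3)cc(OCc3ccc(OC)cc3)c2c1O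
F0 | step 9 | none | none
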